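(Readings and results were computed from invented constants.)

4 questions stand here, and 3 of them ask for the same selectivity: Q divided by Q plus E, for two stirred tanks and a closed flask charged alike.

| flask | L | remark | time |
|---|---|---|---|
| oak | 2 M | run made earlier |  |
| elm | 1.3 M | run made earlier |  |
| birch | 3 M | run made earlier |  |
| theta | 2.0 M | one stirred flow tank at steady state, fed with the mixture as stated, mean residence time 6.0 d |  |
| eta | 2.0 M | one stirred flow tank at steady state, fed with the mixture as stated, mean residence time 60.0 d |  |
| gamma | 2.0 M | a closed flask charged with all of it at once and left for 6.0 d | 6.0 d |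

| run | time / d | Q / % | E / % |
|---|---|---|---|
| oak | 0.417 | 28 | 13 |
| oak | 1.25 | 31 | 30 |
| oak | 2.50 | 28 | 34 |
| oak | 4.00 | 28 | 35 |
| elm | 0.417 | 26 | 15 |
| elm | 1.25 | 30 | 32 |
| elm | 2.50 | 26 | 38 |
| elm | 4.00 | 26 | 41 |
| birch | 0.250 | 20 | 11 |
| birch | 0.625 | 31 | 13 |
| birch | 1.67 | 28 | 29 |
| birch | 4.00 | 23 | 33 |

(scatter of a reading: 1.5 percentage points)

- the set-up with the highest share of Q in all that became Q or E, at the outlet or at the end ("none" if the first two lie within 2 percentage points) (theta / eta / gamma / none)
- share of Q in all that became Q or E, at the outlet or at the end, theta
- share of Q in all that became Q or E, at the outlet or at the end, eta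
- share of Q in all that became Q or E, at the outlet or at the end, gamma

- the stated concentrations are those of everything mixed, before any reaction; amounts are the same in each set-up
- the analysis behind the earlier runs scatters by 1.5 percentage points, standard deviation
- the earlier runs were made in a closed, stirred flask
- a reading or a percentage of Q counts all its forms, free or not

I read the oak run, which has the charge of the new flasks, from fastest to slowest. Q comes first: it reads 28% at 0.417 d and 28% at 4.00 d, so I hold it flat at that reading. E comes next. I join its two ends, the start at nothing and the last reading of 35%, by one exponential through its first reading, which gives 0.898 d, the lag of E, meaning the time constant with which E nears its plateau.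

The residence time comes last. A stirred tank mixes ages exponentially (the residence-time distribution), so, treating each parcel as a small oak flask, its E is the plateau times residence time over residence time plus lag. That is an assumption, since the last reading of E is 41% in the elm run and 33% in the birch run, so the plateau moves with the charge. The E of theta, with a residence time of 6.0 d, then falls short of the plateau by 13.0% of it, and the E of eta by 1.47% of it. My shares are 47.9% for theta, 44.8% for eta and 44.4% for gamma, so I choose theta.

The forecast differs, choosing gamma with 41%, 39% and 44% for theta, eta and gamma. Its ground is: “I therefore read this as L→Q→E on an agent or catalyst that dies within about a day”.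

The simulation gives theta, with 46.5% for theta, 40.1% for eta and 40.9% for gamma.

    L + Q ⇌ J, settled at all times (K = 1.40 /M)
    E ⇌ L (k = 0.00790 /h)
    Q ⇌ E (K = 1.90, k = 0.0430 /h)
    2 L → D (k = 0.00940 /M/h)
    L ⇌ Q (K = 1.50, k = 0.0610 /h)

My theta stands 1.4 percentage points high, but my eta stands 4.7 points high and my gamma 3.5 points high. I use the same lag on the gamma flask read early, at 40 h: my estimate of E there is 29.5%, which with Q held at 28% gives a share of 48.7%. That neighbour holds Q 29.2%, all its forms counted, and E 30.7%, and its share is 48.7%.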